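**Strategy.** The route rests on cutting the bond between indole C5 and the benzylic CH of the trans-ethene bridge. That CH is brought in as a one-carbon linchpin, bis(pinacolboryl)methane. In one pot it olefinates the neopentyl aldehyde on the quaternary cyclohexene carbon C1 (boron-Wittig), and the resulting (E)-alkenylboronate is cross-coupled with a 5-bromoindole (Suzuki–Miyaura), so three components are joined. The step exploits the quaternary C1 of the cyclohexene ring: no α-hydrogen, hence no epimerisation, and high E-selectivity. The aldehyde comes from a catalytic enantioselective endo Diels–Alder reaction of methacrolein with an indolyl diene. Both indole units derive from one reverse-prenylated 5-bromoindole.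

Key step: step 5

Remark: the cyclohexene is numbered C1 (quaternary carbon with methyl and the ethene bridge), C2 (CH carrying the second indole), C3=C4(CH3), C5, C6. The indole of the diene half is N-tosylated to protect it from the cationic boron catalyst of step 4; the tosyl group is removed in step 6.

**Step 1**
Reactants: 1 5-bromo-1H-indole; 2 isoprene (2-methylbuta-1,3-diene)
Product: 3 5-bromo-3-(2-methylbut-3-en-2-yl)-1H-indole
Conditions: [Rh(cod)Cl]2 (2.5 mol%), DTBM-Segphos (5 mol%), (PhO)2PO2H (10 mol%), isoprene (5 equiv), DCE, 60 °C, sealed tube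
Reagents that add atoms: none
Why: Rhodium-hydride-catalysed hydroarylation of a 1,3-diene (reverse prenylation): Rh–H adds to isoprene to give a 1,1-dimethyl-π-allyl rhodium species, which indole C3 attacks at the more substituted allyl terminus, while the aryl bromide and the N–H stay untouched.

**Step 2**
Reactants: 3 5-bromo-3-(2-methylbut-3-en-2-yl)-1H-indole
Product: 4 5-bromo-3-(2-methylbut-3-en-2-yl)-1-(p-toluenesulfonyl)-1H-indole
Conditions: NaH, THF, 0 °C; TsCl, 0 °C → rt
Reagents that add atoms: p-toluenesulfonyl chloride, Cc1ccc(S(=O)(=O)Cl)cc1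
Why: N-sulfonylation of the sodium indolide (C3 is blocked); the tosyl group lowers the nucleophilicity and acid sensitivity of this indole for the Lewis-acid step 4.

**Step 3**
Reactants: 5 2-methylbut-1-en-3-yne; 6 pinacolborane; 4 5-bromo-3-(2-methylbut-3-en-2-yl)-1-tosyl-1H-indole
Product: 8 5-[(E)-3-methylbuta-1,3-dien-1-yl]-3-(2-methylbut-3-en-2-yl)-1-tosyl-1H-indole, via dienylboronate 7 (not isolated)
Conditions: Cp2Zr(H)Cl (5 mol%), Et3N (10 mol%), CH2Cl2, 40 °C, sealed; then 4, Pd(dppf)Cl2 (5 mol%), aq. K3PO4, THF, 60 °C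
Reagents that add atoms: none
Why: Zirconocene-hydride-catalysed syn-hydroboration of the terminal alkyne of 5 puts boron on the terminal carbon to give the (E)-dienylboronate, which undergoes Suzuki–Miyaura coupling with the aryl bromide with retention of alkene geometry; the N-tosyl group and the hindered 1,1-dimethylallyl alkene are inert to phosphate base and to carbopalladation at 60 °C.

**Step 4**
Reactants: 8 5-[(E)-3-methylbuta-1,3-dien-1-yl]-3-(2-methylbut-3-en-2-yl)-1-tosyl-1H-indole; 9 methacrolein (2-methylprop-2-enal)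
Product: 10 (1S,2S)-1,4-dimethyl-2-[3-(2-methylbut-3-en-2-yl)-1-tosyl-1H-indol-5-yl]cyclohex-3-ene-1-carbaldehyde (aryl and CHO cis)
Conditions: (S)-3,3-diphenyl-1-(o-tolyl)tetrahydropyrrolo[1,2-c][1,3,2]oxazaborole (o-tolyl CBS oxazaborolidine, 20 mol%), Tf2NH (17 mol%), CH2Cl2, −78 → −40 °C
Reagents that add atoms: none
Why: Catalytic enantioselective Diels–Alder reaction: the triflimide-activated (S)-oxazaborolidinium binds s-trans methacrolein (formyl C–H···O contact) and its phenyl group screens the Cα Si face, so the diene adds to the Re face with its CH2 terminus on the enal β-carbon (ortho/para rule) through the formyl-endo transition state, which sets C1 (S) and C2 (S) with aryl and CHO cis.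

**Step 5**
Reactants: 10 the (1S,2S)-aldehyde; 11 bis(pinacolboryl)methane (bis(4,4,5,5-tetramethyl-1,3,2-dioxaborolan-2-yl)methane); 3 5-bromo-3-(2-methylbut-3-en-2-yl)-1H-indole
Product: 13 5-{(E)-2-[(1R,2R)-1,4-dimethyl-2-(3-(2-methylbut-3-en-2-yl)-1-tosyl-1H-indol-5-yl)cyclohex-3-en-1-yl]ethenyl}-3-(2-methylbut-3-en-2-yl)-1H-indole, via alkenylboronate 12 (not isolated)
Conditions: 2,2,6,6-tetramethylpiperidine, n-BuLi, THF, 0 °C; 11 (1.15 equiv), 0 °C; 10, −78 °C → rt; then 3 (1.3 equiv), Pd(OAc)2 (5 mol%), SPhos (10 mol%), aq. K3PO4, 60 °C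
Reagents that add atoms: none
Why: Lithiated 11 adds to the formyl group of 10, and the β-alkoxide attacks one boron and leaves with it in a syn B–O elimination (boron-Wittig olefination) to give alkenylboronate 12; after addition of 3, palladium(0) inserts into the indole C5–Br bond, phosphate-assisted transmetalation transfers the alkenyl group and reductive elimination forms the C5–CH bond with retention of alkene geometry (Suzuki–Miyaura coupling). The closest known reaction types are the boron-Wittig olefination of aldehydes with geminal bis(boronates) and the alkenylboronate–aryl bromide cross-coupling, here telescoped in one flask. No ring is closed and no stereocentre is created; because C1 of the cyclohexene is quaternary, 10 cannot enolise, so C1 and the adjacent C2 pass through the basic medium unchanged. The E geometry is set in the elimination, where the bulky quaternary C1 substituent and the retained boryl group take up an anti arrangement. The step needs chemoselectivity for boron-to-palladium transfer over Heck arylation of the two 1,1-dimethylallyl vinyl groups and the ring alkene; this is secured by placing boron only on the linchpin carbon and by the neopentyl hindrance of the competing alkenes at 60 °C.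

**Step 6**
Reactants: 13 the N-tosyl coupling product
Product: 14 5-{(E)-2-[(1R,2R)-1,4-dimethyl-2-(3-(2-methylbut-3-en-2-yl)-1H-indol-5-yl)cyclohex-3-en-1-yl]ethenyl}-3-(2-methylbut-3-en-2-yl)-1H-indole (target)
Conditions: KOH, MeOH–THF–H2O, 65 °C
Reagents that add atoms: none
Why: Hydroxide/methoxide attack at sulfur cleaves the N-sulfonyl indole (sulfonamide solvolysis with the indolide as leaving group); the alkenes and the two stereocentres are not base-labile and stay untouched.

**Compound list**
1 | 5-bromo-1H-indole | Brc1ccc2[nH]ccc2c1 | starting material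
2 | isoprene | C=CC(C)=C | starting material
3 | 5-bromo-3-(2-methylbut-3-en-2-yl)-1H-indole | C=CC(C)(C)c1c[nH]c2ccc(Br)cc12 | intermediate
4 | 5-bromo-3-(2-methylbut-3-en-2-yl)-1-tosyl-1H-indole | C=CC(C)(C)c1cn(S(=O)(=O)c2ccc(C)cc2)c2ccc(Br)cc12 | intermediate
5 | 2-methylbut-1-en-3-yne | C=C(C)C#C | starting material
6 | pinacolborane | CC1(C)OBOC1(C)C | starting material
7 | (E)-4,4,5,5-tetramethyl-2-(3-methylbuta-1,3-dien-1-yl)-1,3,2-dioxaborolane | C=C(C)/C=C/B1OC(C)(C)C(C)(C)O1 | intermediate
8 | 5-[(E)-3-methylbuta-1,3-dien-1-yl]-3-(2-methylbut-3-en-2-yl)-1-tosyl-1H-indole | C=C(C)/C=C/c1ccc2c(c1)c(C(C)(C)C=C)cn2S(=O)(=O)c1ccc(C)cc1 | intermediate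
9 | methacrolein | C=C(C)C=O | starting material
10 | (1S,2S)-1,4-dimethyl-2-[3-(2-methylbut-3-en-2-yl)-1-tosyl-1H-indol-5-yl]cyclohex-3-ene-1-carbaldehyde | O=C[C@@]1(C)CCC(C)=C[C@H]1c1ccc2c(c1)c(C(C)(C)C=C)cn2S(=O)(=O)c1ccc(C)cc1 | intermediate
11 | bis(pinacolboryl)methane | CC1(C)OB(CB2OC(C)(C)C(C)(C)O2)OC1(C)C | starting material
12 | 2-{(E)-2-[(1R,2R)-1,4-dimethyl-2-(3-(2-methylbut-3-en-2-yl)-1-tosyl-1H-indol-5-yl)cyclohex-3-en-1-yl]ethenyl}-4,4,5,5-tetramethyl-1,3,2-dioxaborolane | CC1(C)OB(/C=C/[C@@]2(C)CCC(C)=C[C@H]2c2ccc3c(c2)c(C(C)(C)C=C)cn3S(=O)(=O)c2ccc(C)cc2)OC1(C)C | intermediate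
13 | 5-{(E)-2-[(1R,2R)-1,4-dimethyl-2-(3-(2-methylbut-3-en-2-yl)-1-tosyl-1H-indol-5-yl)cyclohex-3-en-1-yl]ethenyl}-3-(2-methylbut-3-en-2-yl)-1H-indole | C=CC(C)(C)c1c[nH]c2ccc(/C=C/[C@@]3(C)CCC(C)=C[C@H]3c3ccc4c(c3)c(C(C)(C)C=C)cn4S(=O)(=O)c3ccc(C)cc3)cc12 | intermediate
14 | 5-{(E)-2-[(1R,2R)-1,4-dimethyl-2-(3-(2-methylbut-3-en-2-yl)-1H-indol-5-yl)cyclohex-3-en-1-yl]ethenyl}-3-(2-methylbut-3-en-2-yl)-1H-indole | C=CC(C)(C)c1c[nH]c2ccc(/C=C/[C@@]3(C)CCC(C)=C[C@H]3c3ccc4[nH]cc(C(C)(C)C=C)c4c3)cc12 | target

**Step count and risks**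
Total step count: 6. Longest linear sequence: 6 (1 → 3 → 4 → 8 → 10 → 13 → 14).

Steps most likely to fail:

1. Step 4. Formyl-endo or facial control may be insufficient for this untested diene/enal pair, or the cationic boron catalyst may oligomerise the electron-rich aryl diene. Fallback: setting out from 8 (with 9), a Me2AlCl-promoted Diels–Alder reaction (CH2Cl2, −78 °C) should give the cis aldehyde as the racemate, that is 10 accompanied by its (1R,2R)-enantiomer F2. Preparative chromatography on a chiral stationary phase then provides 10, where the fallback comes back to the route.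

2. Step 5. The bulky lithiated geminal diboronate may add sluggishly to the neopentyl aldehyde next to the aryl-bearing C2, or lithium borate residues may retard transmetalation so that protodeboronation competes. Fallback: setting out from 10, Ohira–Bestmann homologation (dimethyl (1-diazo-2-oxopropyl)phosphonate, K2CO3, MeOH, rt) should give the terminal alkyne (1S,2S)-1-ethynyl-1,4-dimethyl-2-[3-(2-methylbut-3-en-2-yl)-1-tosyl-1H-indol-5-yl]cyclohex-3-ene F1. Zirconocene-hydride-catalysed hydroboration of F1 with pinacolborane 6 is chemoselective for the alkyne and comes back to the route at 12, now isolated. Compound 12 is then coupled with 3 under the palladium conditions of step 5 to give 13.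

3. Step 1. The indole may attack the unsubstituted allyl terminus (linear prenyl), N- or double alkylation may occur, or the Brønsted co-catalyst may promote 3→2 migration of the 1,1-dimethylallyl group. Fallback: setting out from 1, a base-mediated iridium-catalysed allylic substitution ([Ir(cod)Cl]2, phosphoramidite ligand, KOtBu, Et3B, THF, rt) is used with tert-butyl 2-methylbut-3-en-2-yl carbonate F3, itself made from 2-methylbut-3-en-2-ol and Boc2O (n-BuLi, THF). The N-boryl indolide attacks the tertiary terminus of the allyl–iridium species under non-acidic conditions, and the fallback comes back to the route at 3.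

**Further compounds**
F1 | step 5 | (1S,2S)-1-ethynyl-1,4-dimethyl-2-[3-(2-methylbut-3-en-2-yl)-1-tosyl-1H-indol-5-yl]cyclohex-3-ene | C#C[C@@]1(C)CCC(C)=C[C@H]1c1ccc2c(c1)c(C(C)(C)C=C)cn2S(=O)(=O)c1ccc(C)cc1
F2 | step 4 | (1R,2R)-1,4-dimethyl-2-[3-(2-methylbut-3-en-2-yl)-1-tosyl-1H-indol-5-yl]cyclohex-3-ene-1-carbaldehyde (enantiomer of 10 in the racemate) | O=C[C@]1(C)CCC(C)=C[C@@H]1c1ccc2c(c1)c(C(C)(C)C=C)cn2S(=O)(=O)c1ccc(C)cc1
F3 | step 1 | tert-butyl 2-methylbut-3-en-2-yl carbonate | C=CC(C)(C)OC(=O)OC(C)(C)C
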